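Ring C of the flavonol is disconnected at C4–C4a. The key step makes this bond by intramolecular Friedel–Crafts acylation of an aryloxyacrylic acid and so delivers the complete 3-oxygenated flavone core in one operation, since O1–C2 and the C3 oxygen are already in place. The step relies on C4a of ring A: flanked by O1 and the 5-oxygen and para to the 7-oxygen, it is the most electron-rich carbon of the symmetric 3,5-dimethoxyphenoxy unit. The precursor is (E)-3-(3-bromo-4-methoxyphenyl)-3-(3,5-dimethoxyphenoxy)-2-methoxyacrylic acid, built from a β-keto ester by enol tosylation and vinylic substitution. The acid-sensitive prenyl group is held back as the 3'-bromide and introduced by Suzuki coupling after a methyl-to-MOM exchange.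

Key step: step 5

Remark on the chemistry: compounds 6 and 8 are expected as E/Z mixtures and are used as such, because the acidic medium of step 5 equilibrates the alkene. The (E) descriptor of acid 9 denotes the isomer with the carboxyl group cis to the aryloxy group, which is the geometry that cyclises. Keto ester 5 is racemic and its stereocentre is erased in step 2.

Step 1
Reactants: 1 3-bromo-4-methoxybenzoic acid; 2 methyl methoxyacetate
Product: 5 methyl 3-(3-bromo-4-methoxyphenyl)-2-methoxy-3-oxopropanoate (racemic), via acyl imidazolide 3 (not isolated), via lithium enolate 4 (not isolated)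
Conditions: 1, CDI, THF, rt; then added to 2 (1.2 equiv) + LiN(SiMe3)2 (2.2 equiv), THF, −78 °C; 1 M HCl quench
Reagents that add atoms: none
Why: Claisen-type C-acylation of a lithium ester enolate by an acyl imidazolide is a standard β-keto ester synthesis, the surplus base storing the product as its enolate so that over-addition is prevented, and the aryl bromide is inert to the amide base at −78 °C.

Step 2
Reactants: 5 methyl 3-(3-bromo-4-methoxyphenyl)-2-methoxy-3-oxopropanoate
Product: 6 methyl 3-(3-bromo-4-methoxyphenyl)-2-methoxy-3-(tosyloxy)acrylate (E/Z mixture)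
Conditions: TsCl, Et3N, N-methylimidazole (cat.), MeCN, 0 °C → rt
Reagents that add atoms: p-toluenesulfonyl chloride, Cc1ccc(cc1)S(Cl)(=O)=O
Why: O-sulfonylation of the β-keto ester enolate with the N-sulfonylimidazolium species is an established route to fully substituted enol tosylates, and the α-methoxy group leaves only this one enolisation site.

Step 3
Reactants: 6 methyl 3-(3-bromo-4-methoxyphenyl)-2-methoxy-3-(tosyloxy)acrylate; 7 3,5-dimethoxyphenol
Product: 8 methyl 3-(3-bromo-4-methoxyphenyl)-3-(3,5-dimethoxyphenoxy)-2-methoxyacrylate (E/Z mixture)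
Conditions: Cs2CO3, DMF, 80 °C
Reagents that add atoms: none
Why: Nucleophilic vinylic substitution by addition–elimination, in which the cesium phenoxide adds through oxygen to the β-carbon of the β-sulfonyloxy acrylate and the resulting ester enolate expels tosylate, as in the classical preparation of β-aryloxycinnamates from β-halo- or β-sulfonyloxycinnamates.

Step 4
Reactants: 8 methyl 3-(3-bromo-4-methoxyphenyl)-3-(3,5-dimethoxyphenoxy)-2-methoxyacrylate
Product: 9 (E)-3-(3-bromo-4-methoxyphenyl)-3-(3,5-dimethoxyphenoxy)-2-methoxyacrylic acid (any Z isomer is carried along)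
Conditions: LiOH, THF/MeOH/H2O, 50 °C; then cold 1 M HCl to pH 3
Reagents that add atoms: lithium hydroxide, [Li+].[OH-]
Why: Ordinary saponification by acyl–oxygen cleavage, which the aryl enol ether, the aryl bromide and the methyl ethers should tolerate, followed by brief cold acidification that does not hydrolyse the vinylogous carbonate.

Step 5
Reactants: 9 (E)-3-(3-bromo-4-methoxyphenyl)-3-(3,5-dimethoxyphenoxy)-2-methoxyacrylic acid
Product: 11 3'-bromo-3,5,7,4'-tetramethoxyflavone [2-(3-bromo-4-methoxyphenyl)-3,5,7-trimethoxy-4H-chromen-4-one], via mixed anhydride 10 (not isolated)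
Conditions: (CF3CO)2O (2 equiv), CH2Cl2, 0 °C → rt
Reagents that add atoms: none
Why: Trifluoroacetic anhydride turns the carboxyl group into the mixed anhydride 10 (or the acylium ion derived from it), the ring carbon ortho to the ether oxygen attacks this acyl carbon, and loss of a proton restores the aromaticity of ring A. The closest known reaction is the intramolecular Friedel–Crafts acylation of β-aryloxycinnamic acids to flavones under anhydride or P2O5/MeSO3H activation. Ring C closes by 6-exo-trig attack of the arene carbon on the anhydride carbonyl (6-exo-dig if the free acylium ion is involved), forming C4–C4a; no stereocentre is created. Regiochemistry on ring A is not an issue because the two carbons ortho to the ether oxygen are equivalent by symmetry and the para carbon cannot reach the acyl group. Closure onto ring B to an indenone is disfavoured because its available carbons are meta to the methoxy group and the ring carries bromine, whereas ring A is a phloroglucinol-type nucleophile. Only the E acid places the carboxyl next to the aryloxy group, but the push–pull alkene should isomerise in the acidic medium so that both isomers converge, and the new carbonyl then deactivates ring A against further acylation.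

Step 6
Reactants: 11 3'-bromo-3,5,7,4'-tetramethoxyflavone
Product: 12 3'-bromokaempferol [2-(3-bromo-4-hydroxyphenyl)-3,5,7-trihydroxy-4H-chromen-4-one]
Conditions: BBr3 (10 equiv), CH2Cl2, −78 °C → 40 °C; H2O quench
Reagents that add atoms: none
Why: Lewis acid cleavage of aryl and enol methyl ethers by BBr3 is standard for polymethoxyflavones, and the aryl bromide and the pyrone survive it.

Step 7
Reactants: 12 3'-bromokaempferol
Product: 13 2-[3-bromo-4-(methoxymethoxy)phenyl]-3,5,7-tris(methoxymethoxy)-4H-chromen-4-one
Conditions: NaH (6 equiv), MOMCl (6 equiv), DMF, 0 °C → rt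
Reagents that add atoms: chloromethyl methyl ether, COCCl
Why: Williamson-type O-alkylation of the preformed sodium phenoxides, the excess of strong base ensuring that the hydrogen-bonded 5-hydroxyl also reacts.

Step 8
Reactants: 13 2-[3-bromo-4-(methoxymethoxy)phenyl]-3,5,7-tris(methoxymethoxy)-4H-chromen-4-one; 14 prenylboronic acid pinacol ester
Product: 15 3,5,7-tris(methoxymethoxy)-2-[4-(methoxymethoxy)-3-(3-methylbut-2-en-1-yl)phenyl]-4H-chromen-4-one
Conditions: PdCl2(IPent)(3-chloropyridine) (5 mol %; IPent = 1,3-bis(2,6-di(pentan-3-yl)phenyl)imidazol-2-ylidene), 5 M aq KOH, THF, 65 °C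
Reagents that add atoms: none
Why: Suzuki–Miyaura coupling of an aryl bromide with an allylic boronate, for which oxidative addition to zerovalent palladium bearing this bulky carbene ligand is known to be followed by reductive elimination at the α-carbon to give the linear prenyl arene, while the MOM acetals are stable to aqueous base.

Step 9
Reactants: 15 3,5,7-tris(methoxymethoxy)-2-[4-(methoxymethoxy)-3-(3-methylbut-2-en-1-yl)phenyl]-4H-chromen-4-one
Product: 16 isolicoflavonol [3,5,7-trihydroxy-2-[4-hydroxy-3-(3-methylbut-2-en-1-yl)phenyl]-4H-chromen-4-one]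
Conditions: HCl (2 M in MeOH), THF, rt → 40 °C, stopped at full conversion
Reagents that add atoms: none
Why: Acid-catalysed transacetalisation of the four MOM ethers to methanol proceeds under conditions mild enough to leave an ortho-prenylphenol uncyclised, as is usual for prenylated flavonoids.

Compound list
1 | 3-bromo-4-methoxybenzoic acid | COc1ccc(C(=O)O)cc1Br | starting material
2 | methyl methoxyacetate | COCC(=O)OC | starting material
3 | 1-(3-bromo-4-methoxybenzoyl)-1H-imidazole | COc1ccc(C(=O)n2ccnc2)cc1Br | intermediate
4 | lithium enolate of methyl methoxyacetate | COC=C(OC)O[Li] | intermediate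
5 | methyl 3-(3-bromo-4-methoxyphenyl)-2-methoxy-3-oxopropanoate (racemic) | COC(=O)C(OC)C(=O)c1ccc(OC)c(Br)c1 | intermediate
6 | methyl 3-(3-bromo-4-methoxyphenyl)-2-methoxy-3-(tosyloxy)acrylate (E/Z mixture, geometry unspecified) | COC(=O)C(OC)=C(OS(=O)(=O)c1ccc(C)cc1)c1ccc(OC)c(Br)c1 | intermediate
7 | 3,5-dimethoxyphenol | COc1cc(O)cc(OC)c1 | starting material
8 | methyl 3-(3-bromo-4-methoxyphenyl)-3-(3,5-dimethoxyphenoxy)-2-methoxyacrylate (E/Z mixture, geometry unspecified) | COC(=O)C(OC)=C(Oc1cc(OC)cc(OC)c1)c1ccc(OC)c(Br)c1 | intermediate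
9 | (E)-3-(3-bromo-4-methoxyphenyl)-3-(3,5-dimethoxyphenoxy)-2-methoxyacrylic acid | OC(=O)/C(OC)=C(\Oc1cc(OC)cc(OC)c1)c1ccc(OC)c(Br)c1 | intermediate
10 | (E)-3-(3-bromo-4-methoxyphenyl)-3-(3,5-dimethoxyphenoxy)-2-methoxyacrylic trifluoroacetic anhydride | FC(F)(F)C(=O)OC(=O)/C(OC)=C(\Oc1cc(OC)cc(OC)c1)c1ccc(OC)c(Br)c1 | intermediate
11 | 3'-bromo-3,5,7,4'-tetramethoxyflavone | COc1cc(OC)c2c(=O)c(OC)c(-c3ccc(OC)c(Br)c3)oc2c1 | intermediate
12 | 3'-bromokaempferol | Oc1cc(O)c2c(=O)c(O)c(-c3ccc(O)c(Br)c3)oc2c1 | intermediate
13 | 2-[3-bromo-4-(methoxymethoxy)phenyl]-3,5,7-tris(methoxymethoxy)-4H-chromen-4-one | COCOc1cc(OCOC)c2c(=O)c(OCOC)c(-c3ccc(OCOC)c(Br)c3)oc2c1 | intermediate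
14 | prenylboronic acid pinacol ester | CC(C)=CCB1OC(C)(C)C(C)(C)O1 | starting material
15 | 3,5,7-tris(methoxymethoxy)-2-[4-(methoxymethoxy)-3-(3-methylbut-2-en-1-yl)phenyl]-4H-chromen-4-one | COCOc1cc(OCOC)c2c(=O)c(OCOC)c(-c3ccc(OCOC)c(CC=C(C)C)c3)oc2c1 | intermediate
16 | isolicoflavonol | CC(C)=CCc1cc(-c2oc3cc(O)cc(O)c3c(=O)c2O)ccc1O | target

Total step count: 9
Longest linear sequence: 9 steps (1 → 16)

Steps most likely to fail

Step 3. The phenoxide must add to a tetrasubstituted alkene whose β-carbon is made electron-richer by the α-methoxy and β-anisyl groups. Addition may therefore be slow, and transfer of the sulfonyl group to the phenoxide (attack at sulfur) or C-alkylation of the ambident phenoxide could take over. The fallback sets out from keto ester 5 and returns at 8. Treatment of 5 with Ph3PCl2 and Et3N in MeCN should give methyl 3-(3-bromo-4-methoxyphenyl)-3-chloro-2-methoxyacrylate F1, a vinylogous acid chloride that has no sulfur electrophile and tolerates forcing conditions. Sodium 3,5-dimethoxyphenoxide (from 7 and NaH) in DMSO at 100 °C should then displace chloride in the classical β-chlorocinnamate manner to give 8.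

Step 5. Ring closure may be outrun by intermolecular trifluoroacetylation of the very electron-rich ring A or by acid-induced cleavage of the aryl enol ether. The fallback closes ring C at O1–C2 instead; it sets out from 7 and 1 and returns at 11. Phenol 7 is C-acylated ortho to its hydroxyl with methoxyacetic acid and BF3·OEt2 at 80 °C to 1-(2-hydroxy-4,6-dimethoxyphenyl)-2-methoxyethan-1-one F2. Acid 1 is converted with oxalyl chloride and catalytic DMF into 3-bromo-4-methoxybenzoyl chloride F3, which esterifies F2 in pyridine to 3,5-dimethoxy-2-(2-methoxyacetyl)phenyl 3-bromo-4-methoxybenzoate F4. Baker–Venkataraman rearrangement (KOH, pyridine, 50 °C) should give 1-(3-bromo-4-methoxyphenyl)-3-(2-hydroxy-4,6-dimethoxyphenyl)-2-methoxypropane-1,3-dione F5, and cyclodehydration (H2SO4, AcOH, 100 °C) leads to flavone 11.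

Step 8. Transmetalation through the γ-carbon may deliver the branched 1,1-dimethylallyl isomer, and hot aqueous hydroxide may open the pyrone ring at C2. The fallback sets out from 13 and returns at 15. A neutral Stille coupling with allyltributylstannane (Pd(PPh3)4, toluene, 100 °C) has no regiochemical ambiguity and should give 2-[3-allyl-4-(methoxymethoxy)phenyl]-3,5,7-tris(methoxymethoxy)-4H-chromen-4-one F6. Olefin cross-metathesis of F6 with excess 2-methyl-2-butene (second-generation Grubbs catalyst RuCl2(=CHPh)(H2IMes)(PCy3), CH2Cl2, 40 °C) converts the allyl into the prenyl group of 15.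

Further compounds
F1 | step 3 | methyl 3-(3-bromo-4-methoxyphenyl)-3-chloro-2-methoxyacrylate (E/Z mixture) | COC(=O)C(OC)=C(Cl)c1ccc(OC)c(Br)c1
F2 | step 5 | 1-(2-hydroxy-4,6-dimethoxyphenyl)-2-methoxyethan-1-one | COCC(=O)c1c(O)cc(OC)cc1OC
F3 | step 5 | 3-bromo-4-methoxybenzoyl chloride | COc1ccc(C(Cl)=O)cc1Br
F4 | step 5 | 3,5-dimethoxy-2-(2-methoxyacetyl)phenyl 3-bromo-4-methoxybenzoate | COCC(=O)c1c(OC(=O)c2ccc(OC)c(Br)c2)cc(OC)cc1OC
F5 | step 5 | 1-(3-bromo-4-methoxyphenyl)-3-(2-hydroxy-4,6-dimethoxyphenyl)-2-methoxypropane-1,3-dione (racemic) | COC(C(=O)c1ccc(OC)c(Br)c1)C(=O)c1c(O)cc(OC)cc1OC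
F6 | step 8 | 2-[3-allyl-4-(methoxymethoxy)phenyl]-3,5,7-tris(methoxymethoxy)-4H-chromen-4-one | COCOc1cc(OCOC)c2c(=O)c(OCOC)c(-c3ccc(OCOC)c(CC=C)c3)oc2c1
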